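The data come from a simulation with made-up constants; noise was put on by code.

**The earlier run.** The earlier run, theta, had twice the enzyme of the new flask, with the same substrate in the same portions.

- theta: substrate 0.10 M (in portions, 4); enzyme 16 µM; run made earlier; portions every 1.2 s
- flask: substrate 0.10 M (in portions, 4); enzyme 8.0 µM; time 20 min; the portions of substrate follow each other after 1.2 s, the first at the start

- theta (time / min: substrate / %, target / %, isomer of the product / %): 0.333: 60.9, 24.4, 4.9; 0.667: 37.4, 36.2, 15.7; 1.50: 10.3, 36.5, 49.0; 4.00: 0.3, 24.1, 75.9

(standard deviation of a reading: 0.3 percentage points)

- a reading or a percentage of target counts all its forms, free or not
- the reaction counts as stopped when no species that holds the substrate changes by six tenths of a point or more over the second half of the time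
- no earlier run changes the charge of enzyme; that part of a forecast is a guess
- a reading of substrate is of its free form alone

1. which holds at 20 min: what has brought the reaction to rest, or that it has not come to rest (no working catalyst is left / all of the substrate has reacted / forward and back rates have come level / it is still moving)
2. conversion of substrate at 20 min
3. amount of target at 20 min, in percent of the substrate charged
4. amount of isomer of the product at 20 min, in percent of the substrate charged

**Matching time.** No run varies the enzyme, so this step is a guess: suppose the steps go in proportion to enzyme. Then, with the substrate charge and its portions held, the measure of a flask is its matching time 10.0 min, which is the flask's time multiplied by its enzyme and divided by the enzyme of the earlier run. The matching time of the new flask therefore lies beyond the last reading of the earlier run, at 4.00 min.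

**Two ways.** Is substrate used up at that last reading? First, the decay: from 0.333 min to 1.50 min in the earlier run, the readings of free substrate fall at 1.52 min⁻¹, which leaves 0.229% at 4.00 min. Second, the balance: the readings of target and isomer of the product add up to 100%, so what remains for substrate lies within the scatter of 0.3 percentage points, and so does the figure from the decay. But at 0.333 min the balance gives 70.7% against a reading of 60.9%. It cheats there by 9.8 points, so some charge then seems to sit in a form no column shows. Trust it late, not early. Your reckoning for the new flask is that substrate has reacted away, with the decay leaving <0.001% at the matching time. The earlier run has no later reading, so you take the split of its last one as a guess, 24.1% target and 75.9% isomer of the product.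

**The forecast.** The forecast names this end: forward and back rates have come level. It gives conversion 100%, target 23.2% (range 21.5% to 24.7%) and isomer of the product 76.8%. Its ground: “Twenty minutes is ample, so substrate is gone and equilibrium is reached”. Its target lies below yours; like you it has substrate gone, but it names the levelling of rates as the end.

**The flask.** The new flask ends so: all of the substrate has reacted. It gives conversion 100%, target 23.8% and isomer of the product 76.2%. Substrate, the limiting reagent, is first to run out, with 0.00700% left at 10.0 min. The new flask reached half of its conversion at 0.952 min, a matching time of 0.476 min, where the decay read from the earlier run leaves 49.0% substrate.

    substrate + enzyme → target + enzyme, rate k1*[substrate]*[enzyme]/(1 + ([substrate]/Km1)) (48.0 mM, k = 19000 M⁻¹ s⁻¹)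
    enzyme ⇌ dormant form (K = 5.50, k = 1.00 s⁻¹)
    substrate + target ⇌ idle adduct, settled at all times (K = 11.0 M⁻¹)
    target + enzyme ⇌ isomer of the product + enzyme, rate k4*[enzyme]*[target] forward; the back reaction follows from the equilibrium constant (K = 3.20, k = 13000 M⁻¹ s⁻¹)

**A second flask.** With 2.0 × 10⁻⁶ M of enzyme, the neighbour's matching time is 2.50 min, short of the last reading of the earlier run, and the decay read from that run leaves 2.25% substrate. That neighbour computes to 1.7% free substrate, 27.9% target and 69.9% isomer of the product.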